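## Analysis of the target

Ocophyllal B (10) is a fully aromatic, achiral 2-arylbenzofuran: ring A is the benzo ring (C3a to C7a), ring B the furan (O1, C2, C3) and ring C a 3,4,5-trimethoxyphenyl group on C2. C3 carries a methyl group, C7 a methoxy group and C5 a formyl group. There are no stereocenters, so the problem is one of regiochemistry and oxidation level only. The aldehyde is the sensitive group (oxidation, carbonyl photochemistry, attack by nucleophiles), and the electron-rich C2=C3 bond does not tolerate strong oxidants or prolonged strong acid. The difficulty is to build a 2,3-disubstituted furan onto a benzene ring whose three substituents (O1 on C7a, OMe on C7, CHO on C5) must sit in one fixed pattern, without regioisomers and without a late redox correction. The plan rests on the fact that ring A is syringaldehyde (1) less one methoxy group: C7a–O1 is the phenol oxygen, C7 keeps its OMe, C5 keeps the formyl carbon, and C3a is the carbon that bore the second OMe. That methoxy group can therefore act as a leaving group once C3 has been bonded to C3a. C2, C3, the C3 methyl and ring C are the enol form of ketone 4.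

## Retrosynthetic reasoning

**10 ⇒ 9 (no skeletal bond cut).** The C5 formyl group is traced back to the dimethyl acetal 9. An aryl aldehyde cannot be carried through an irradiation in the presence of an electron-rich enol ether, whereas the acetal is photochemically silent. The forward reaction only has to unmask the aldehyde under mild aqueous acid, which the benzofuran and the aryl methyl ethers tolerate.

**9 ⇒ 7 (C3–C3a cut, methoxy returned to C3a).** C3–C3a is the one bond of ring B whose cleavage leaves two stable halves joined through O1. Putting a methoxy group back on C3a makes ring A a symmetric syringyl ring with two equivalent ortho carbons, so the ring closure has no regiochemical choice to make. The C2=C3 bond becomes the double bond of enol ether 7. The forward reaction has to form C3–C3a at a methoxy-bearing carbon and then lose that methoxy group together with the C3 hydrogen; this passes through ylide 8 and gives the aromatic furan without an oxidant.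

**7 ⇒ 3 + 6 (O1–C2 cut).** The vinyl C–O bond is cut, not the aryl C–O bond, because O1 is already on the ring in 1. The opposite cut would need a hindered aryl halide and an enolate oxygen nucleophile, and ketone enolates arylate at carbon under palladium catalysis. The cut gives two fragments of similar size, phenol 3 and enol triflate 6. The forward reaction has to join a 2,6-disubstituted phenol to a trisubstituted alkenyl electrophile with retention of geometry and without harming the acetal.

**6 ⇒ 4 (enol oxygen activated, via 5).** Ketone 4 has a single enolizable position, so the enolate 5 and the triflate 6 are formed without regiochemical ambiguity. The forward reaction has to deliver O-sulfonylation of the kinetic enolate.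

**3 ⇒ 1 + 2 (acetal formation).** The aldehyde of 1 is masked with orthoformate 2 before the coupling. Acid cannot be used once the enol ether is present, and the acetal also leaves the phenol more electron-rich, which helps the C–O bond-forming step.

## Alternatives that were turned down

**Alternative 1:** Dötz benzannulation on a furan.
- Disconnection: ring A is dismantled at C6–C7, C4–C5 and C3a–C4. C7 with its methoxy group is the carbene carbon of the chromium complex A1, pentacarbonyl{methoxy[4-methyl-5-(3,4,5-trimethoxyphenyl)furan-2-yl]methylidene}chromium, (CO)5Cr=C(OMe)(furyl). C5 and C6 come from the terminal alkyne A2, tert-butyldimethyl(prop-2-yn-1-yloxy)silane, and C4 is a carbonyl ligand.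
- Forward key step: warming A1 with A2 in an ether solvent should give the benzofuran-4-ol A3 by alkyne insertion, carbonyl insertion and closure of the vinylketene onto furan C3. The larger alkyne substituent ends next to the new hydroxyl, so the CH2O carbon sits on C5 and OMe on C7.
- For it: benzannulation of 2-furyl carbene complexes is an established reaction class with predictable regiochemistry, and ring A is made with every substituent placed in one step. On precedent for the key step it is clearly stronger than the chosen route.
- Against it: A3 has an oxygen on C4 that 10 lacks, so sulfonylation and reductive removal, then desilylation and oxidation of the C5 carbinol follow (four steps after the key step). A1 needs a prior furan synthesis, lithiation and a stoichiometric chromium carbonyl source. A3 is a hydroquinone monoether that oxidizes easily to a quinone.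
- Comparison: about ten steps against five. The chosen strategy offers a purchased ring A with the right oxygen pattern and oxidation level, no stoichiometric heavy metal and no deoxygenation.

**Alternative 2:** [4+1] annulation of an ortho-quinone methide with a sulfur ylide, then aromatization.
- Disconnection: C2–C3 and O1–C2 of a 2,3-dihydrobenzofuran. C3 with its methyl is the exocyclic carbon of a quinone methide released from sulfone A4, 4-bromo-2-methoxy-6-[1-(4-methylbenzenesulfonyl)ethyl]phenol. C2 with ring C is the ylide carbon from sulfonium salt A5, dimethyl(3,4,5-trimethoxybenzyl)sulfonium bromide.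
- Forward key step: a carbonate base eliminates sulfinate from A4 and deprotonates A5. Conjugate addition of the ylide (C2–C3) and displacement of the sulfide leaving group by the phenoxide (O1–C2) should give the trans-dihydrobenzofuran A6.
- For it: the annulation type is well established, runs at room temperature without special equipment, and both partners derive from cheap aromatics. On reliability of the ring-forming step it is stronger than the chosen route.
- Against it: a sulfur ylide would epoxidize an aldehyde (Corey–Chaykovsky reaction), so C5 must carry a bromine placeholder and the formyl group is installed afterwards. Two stereocenters (C2, C3) are made only to be destroyed. Dehydrogenation of A6 needs a strong hydride acceptor on a substrate with a very electron-rich ring C and a benzylic methyl group, where over-oxidation is a real risk.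
- Comparison: with the steps needed for A4 and A5 the route runs to seven or eight steps. The chosen strategy reaches the aromatic oxidation level directly, because the departing methoxy group does the work of the oxidant, and it carries the formyl carbon from the start.

**Alternative 3:** Stobbe condensation and anhydride cyclization onto a furan.
- Disconnection: ring A is cut at C7–C7a and C4=C5. C4 is the formyl carbon of furan aldehyde A7, 4-methyl-5-(3,4,5-trimethoxyphenyl)furan-3-carbaldehyde. C5, C6, C7 and the ester carbon come from dimethyl succinate A8.
- Forward: Stobbe condensation of A7 with A8 gives the half-ester A9, (E)-3-(methoxycarbonyl)-4-[4-methyl-5-(3,4,5-trimethoxyphenyl)furan-3-yl]but-3-enoic acid. In the key step, acetylating and dehydrating conditions turn the acid of A9 into a mixed anhydride that acylates the free furan α-carbon (C7–C7a). The ketone enolizes to the phenol and is acetylated, giving A10.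
- For it: every step is classical and scalable, the acyl carbon can reach only one furan position, and nothing is speculative. In certainty per step it is the strongest of the four.
- Against it: A10 has the wrong group at C7 (acetate, not methyl ether) and at C5 (ester, not aldehyde), which costs deacetylation, O-methylation, reduction and re-oxidation. A7, a trisubstituted furan with a free α-position, is itself a multistep target, so the difficulty moves into the starting material.
- Comparison: nine steps or more. The chosen route is about half as long because 1 already holds C5 at the aldehyde level and C7 as the methyl ether.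

Key step: step 4

Remark: 1, 2 and 4 are taken as purchased, and the double-bond geometry of 7 is taken to be irrelevant to step 4, because E/Z photoisomerization precedes closure and both isomers converge on 9.

## Route

Step 1
Reactants: 1 syringaldehyde (4-hydroxy-3,5-dimethoxybenzaldehyde); 2 trimethyl orthoformate
Product: 3 4-(dimethoxymethyl)-2,6-dimethoxyphenol
Conditions: HC(OMe)3 (3 equiv), MeOH, p-TsOH·H2O (1 mol %), rt; then Et3N
Reagents that add atoms: methanol, CO (co-solvent; its methoxy groups exchange with those of 2)
Why: Acid-catalysed acetalization, driven by the orthoformate as water scavenger (it ends as methyl formate); the phenol is not touched. The electron-rich acetal is acid-labile, so the acid is neutralized with Et3N before concentration and 3 is purified by crystallization or on Et3N-deactivated silica.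

Step 2
Reactants: 4 1-(3,4,5-trimethoxyphenyl)propan-1-one
Product: 6 (Z)-1-(3,4,5-trimethoxyphenyl)prop-1-en-1-yl trifluoromethanesulfonate, via potassium (Z)-enolate 5 (not isolated)
Conditions: KN(SiMe3)2 (1.1 equiv), THF, −78 °C; then PhNTf2 (1.1 equiv), −78 °C to 0 °C
Reagents that add atoms: N-phenylbis(trifluoromethanesulfonimide) (PhNTf2), O=S(=O)(N(c1ccccc1)S(=O)(=O)C(F)(F)F)C(F)(F)F; KN(SiMe3)2, C[Si](C)(C)[N-][Si](C)(C)C.[K+] (supplies only the potassium counter-ion of 5)
Why: Enol triflate formation: kinetic deprotonation of an aryl ethyl ketone by a hindered amide base gives the Z(O)-enolate (methyl cis to oxygen, which avoids A(1,3) strain with the aryl group), and O-sulfonylation by PhNTf2 traps it with retention. The ketone has one enolizable position, so there is no regiochemical issue.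

Step 3
Reactants: 6 (Z)-1-(3,4,5-trimethoxyphenyl)prop-1-en-1-yl trifluoromethanesulfonate; 3 4-(dimethoxymethyl)-2,6-dimethoxyphenol
Product: 7 5-(dimethoxymethyl)-1,3-dimethoxy-2-{[(Z)-1-(3,4,5-trimethoxyphenyl)prop-1-en-1-yl]oxy}benzene
Conditions: Pd2(dba)3 (2.5 mol %), t-BuXPhos (7.5 mol %), K3PO4 (2 equiv), toluene, 90 °C
Reagents that add atoms: none
Why: Buchwald–Hartwig-type C–O coupling of an enol triflate with a phenol: oxidative addition of zerovalent palladium into the vinyl C–OTf bond, exchange of triflate for the phenoxide, and C–O reductive elimination, which the bulky biaryl phosphine promotes even for a 2,6-disubstituted, electron-rich phenoxide. Alkene geometry is retained; the weak base K3PO4 spares the acetal and avoids anti-elimination of the triflate to an alkyne.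

Step 4
Reactants: 7 5-(dimethoxymethyl)-1,3-dimethoxy-2-{[(Z)-1-(3,4,5-trimethoxyphenyl)prop-1-en-1-yl]oxy}benzene
Product: 9 5-(dimethoxymethyl)-7-methoxy-3-methyl-2-(3,4,5-trimethoxyphenyl)-1-benzofuran, via carbonyl ylide 8 (not isolated)
Conditions: hν (300 nm, Pyrex), K2CO3 (solid, 3 equiv), degassed MeCN (0.005 M), rt
Reagents that add atoms: none
Why: Proposed new method: excitation of the α-aryloxystyrene chromophore of 7 should let the five-atom, six-electron array C3=C2–O1–C7a=C3a (the enol ether double bond, one oxygen lone pair and one arene double bond) close in conrotatory fashion, which forms C3–C3a and ring B as the dearomatized carbonyl ylide 8 with C3a sp3 and still bearing OMe. The closest known reaction types are the heteroatom-directed photoarylation of aryl vinyl ethers, in which the same kind of ylide forms at a hydrogen-bearing ortho carbon and collapses to a 2,3-dihydrobenzofuran by a 1,4-hydrogen shift, and the non-oxidative photocyclization of ortho-methoxystilbenes, in which the cyclized intermediate aromatizes by losing methanol; the combination of the two on an aryl enol ether has not been shown. In 8 there is no hydrogen on C3a, so the hydrogen-shift exit is closed, while the negative charge of the ylide is delocalized onto C4, C6 and C7a and the charge at C4 can push out methoxide from the adjacent C3a; this restores the benzene ring and leaves an oxocarbenium ion at C2 stabilized by ring C, and carbonate (or the methoxide just released) removes the C3 proton to give the aromatic furan, so the net change is loss of MeOH with no oxidant. Mode of closure of ring B: a photochemical six-electron 1,5-electrocyclization (formally 5-endo, but pericyclic), followed by an E1cB-like elimination. No stereocenter is set: the two transient ones in 8 (C3 and C3a) are erased on aromatization, which is also why E/Z photoisomerization of 7 during irradiation is harmless. Regioselectivity is not needed, since the syringyl ring is symmetric and both ortho carbons carry OMe; what the step needs is chemoselectivity for ylide formation and methoxide loss over photo-Fries-type homolysis of the aryl–O or vinyl–O bond, thermal reversion of 8 and oxidation, and the substrate answers this with a good leaving group exactly at C3a and a cation-stabilizing para-methoxy-substituted ring on C2, supported by oxygen-free, dilute, K2CO3-buffered conditions. The formyl group is kept as its acetal so that no carbonyl n,π* chemistry (Paternò–Büchi addition to the enol ether, hydrogen abstraction) can compete.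

Step 5
Reactants: 9 5-(dimethoxymethyl)-7-methoxy-3-methyl-2-(3,4,5-trimethoxyphenyl)-1-benzofuran
Product: 10 ocophyllal B, 7-methoxy-3-methyl-2-(3,4,5-trimethoxyphenyl)-1-benzofuran-5-carbaldehyde
Conditions: 1 M aq. HCl, THF, rt
Reagents that add atoms: water, O
Why: Acid-catalysed acetal hydrolysis through the aryl-stabilized oxocarbenium ion; the carbonyl oxygen comes from water. The benzofuran and the aryl methyl ethers are inert to dilute aqueous acid at room temperature.

## Compound list

1 | syringaldehyde (4-hydroxy-3,5-dimethoxybenzaldehyde) | COc1cc(C=O)cc(OC)c1O | starting material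
2 | trimethyl orthoformate | COC(OC)OC | starting material
3 | 4-(dimethoxymethyl)-2,6-dimethoxyphenol | COC(OC)c1cc(OC)c(O)c(OC)c1 | intermediate
4 | 1-(3,4,5-trimethoxyphenyl)propan-1-one | CCC(=O)c1cc(OC)c(OC)c(OC)c1 | starting material
5 | potassium (Z)-1-(3,4,5-trimethoxyphenyl)prop-1-en-1-olate (not isolated) | C/C=C(\[O-])c1cc(OC)c(OC)c(OC)c1.[K+] | intermediate
6 | (Z)-1-(3,4,5-trimethoxyphenyl)prop-1-en-1-yl trifluoromethanesulfonate | C/C=C(\OS(=O)(=O)C(F)(F)F)c1cc(OC)c(OC)c(OC)c1 | intermediate
7 | 5-(dimethoxymethyl)-1,3-dimethoxy-2-{[(Z)-1-(3,4,5-trimethoxyphenyl)prop-1-en-1-yl]oxy}benzene | C/C=C(\Oc1c(OC)cc(C(OC)OC)cc1OC)c1cc(OC)c(OC)c(OC)c1 | intermediate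
8 | carbonyl ylide 5-(dimethoxymethyl)-3a,7-dimethoxy-3-methyl-2-(3,4,5-trimethoxyphenyl)-3,3a-dihydro-1-benzofuran-1-ium-2-ide (not isolated; one resonance form drawn; racemic, configuration at C3 and C3a not carried on) | COC1=CC(C(OC)OC)=CC2(OC)C(C)[C-](c3cc(OC)c(OC)c(OC)c3)[O+]=C12 | intermediate
9 | 5-(dimethoxymethyl)-7-methoxy-3-methyl-2-(3,4,5-trimethoxyphenyl)-1-benzofuran | Cc1c(-c2cc(OC)c(OC)c(OC)c2)oc2c(OC)cc(C(OC)OC)cc12 | intermediate
10 | ocophyllal B, 7-methoxy-3-methyl-2-(3,4,5-trimethoxyphenyl)-1-benzofuran-5-carbaldehyde | COc1cc(-c2oc3c(OC)cc(C=O)cc3c2C)cc(OC)c1OC | target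

## Step count and least certain steps

Total step count: 5. Longest linear sequence: 4 steps (1 → 3 → 7 → 9 → 10, or 4 → 6 → 7 → 9 → 10).

**Step 4 (key step, proposed new method).**
- What may go wrong: the excited enol ether may decay mainly by E/Z isomerization and by homolysis of the aryl–O or vinyl–O bond instead of closing onto a methoxy-bearing, shielded ortho carbon. The ylide, once formed, may revert faster than it ejects methoxide. The strongly absorbing benzofuran product may screen the substrate and undergo secondary photoreactions at higher conversion.
- Fallback (known chemistry), from 6 back to the route at 10: anti-elimination of triflic acid from 6 with LiN(i-Pr)2 in THF at −78 °C (in the Z-isomer the C2 hydrogen is anti to the triflate) should give 1,2,3-trimethoxy-5-(prop-1-yn-1-yl)benzene F1. A Larock heteroannulation of F1 with purchased 4-hydroxy-3-iodo-5-methoxybenzaldehyde F2 (Pd(OAc)2, LiCl, Na2CO3, DMF, 100 °C) then builds ring B in one operation. Zerovalent palladium inserts into the C–I bond, syn-carbopalladation places the arene on the methyl-bearing alkyne carbon and palladium on the aryl-bearing one, and C–O reductive elimination with the phenoxide should give 10 directly with the free aldehyde in place. The photochemical C3–C3a closure is replaced by a metal-mediated one, and steps 1, 3 and 5 are not needed.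

**Step 3 (C–O coupling).**
- What may go wrong: slow C–O reductive elimination with the doubly ortho-substituted phenoxide, so that triflyl transfer to the phenoxide (S–O cleavage, returning ketone 4) and base-induced elimination of the triflate take over.
- Fallback, from 3 back to the route at 7: O-acylation of 3 with purchased 3,4,5-trimethoxybenzoyl chloride F3 (Et3N, cat. DMAP, CH2Cl2, 0 °C) should give 4-(dimethoxymethyl)-2,6-dimethoxyphenyl 3,4,5-trimethoxybenzoate F4. Takai–Utimoto ethylidenation of the ester carbonyl of F4 with 1,1-dibromoethane (CC(Br)Br), TiCl4, TMEDA, Zn and cat. PbCl2 in THF at rt should give 7, mainly as the Z-isomer. TiCl4 is complexed with TMEDA and reduced before F4 is added, so the acetal should not meet a free Lewis acid. The cross-coupling is replaced by a carbonyl olefination.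

**Step 2 (enol triflation).**
- What may go wrong: loss of the enol triflate by hydrolysis during isolation (an α-aryl enol triflate with a para-donor ionizes easily) or by anti-elimination under excess base, and erosion of geometric purity.
- Fallback, from 4 back to the route at 7: condensation of 4 with N2H4·H2O (EtOH, reflux) should give [1-(3,4,5-trimethoxyphenyl)propylidene]hydrazine F5. A Barton vinyl iodide synthesis (I2, 1,1,3,3-tetramethylguanidine, THF, 0 °C) should give 5-(1-iodoprop-1-en-1-yl)-1,2,3-trimethoxybenzene F6 as an E/Z mixture. Ullmann-type vinylation of phenol 3 with F6 (CuI, N,N-dimethylglycine, Cs2CO3, dioxane, 90 °C) should give 7; both geometrical isomers are usable. Both the leaving group and the metal are changed.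

**Step 1 (acetalization).**
- What may go wrong: hydrolytic loss of the dimethyl acetal during isolation or later handling, because the para-oxygen and two methoxy groups make the benzylic oxocarbenium ion very easy to form.
- Fallback, from 1 back to the route at 10: acetalization of 1 with 2,2-dimethylpropane-1,3-diol (OCC(C)(C)CO; cat. p-TsOH, toluene, Dean–Stark) should give the more robust cyclic acetal 4-(5,5-dimethyl-1,3-dioxan-2-yl)-2,6-dimethoxyphenol F7. Coupling with 6 as in step 3 should give 2-(3,5-dimethoxy-4-{[(Z)-1-(3,4,5-trimethoxyphenyl)prop-1-en-1-yl]oxy}phenyl)-5,5-dimethyl-1,3-dioxane F8. Irradiation as in step 4 should give 2-[7-methoxy-3-methyl-2-(3,4,5-trimethoxyphenyl)-1-benzofuran-5-yl]-5,5-dimethyl-1,3-dioxane F9. Hydrolysis (2 M aq. HCl, THF, 40 °C) should give 10.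

## Further compounds

F1 | step 4 | 1,2,3-trimethoxy-5-(prop-1-yn-1-yl)benzene | CC#Cc1cc(OC)c(OC)c(OC)c1
F2 | step 4 | 4-hydroxy-3-iodo-5-methoxybenzaldehyde | COc1cc(C=O)cc(I)c1O
F3 | step 3 | 3,4,5-trimethoxybenzoyl chloride | COc1cc(C(=O)Cl)cc(OC)c1OC
F4 | step 3 | 4-(dimethoxymethyl)-2,6-dimethoxyphenyl 3,4,5-trimethoxybenzoate | COC(OC)c1cc(OC)c(OC(=O)c2cc(OC)c(OC)c(OC)c2)c(OC)c1
F5 | step 2 | [1-(3,4,5-trimethoxyphenyl)propylidene]hydrazine | CCC(=NN)c1cc(OC)c(OC)c(OC)c1
F6 | step 2 | 5-(1-iodoprop-1-en-1-yl)-1,2,3-trimethoxybenzene (E/Z mixture) | CC=C(I)c1cc(OC)c(OC)c(OC)c1
F7 | step 1 | 4-(5,5-dimethyl-1,3-dioxan-2-yl)-2,6-dimethoxyphenol | COc1cc(C2OCC(C)(C)CO2)cc(OC)c1O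
F8 | step 1 | 2-(3,5-dimethoxy-4-{[(Z)-1-(3,4,5-trimethoxyphenyl)prop-1-en-1-yl]oxy}phenyl)-5,5-dimethyl-1,3-dioxane | C/C=C(\Oc1c(OC)cc(C2OCC(C)(C)CO2)cc1OC)c1cc(OC)c(OC)c(OC)c1
F9 | step 1 | 2-[7-methoxy-3-methyl-2-(3,4,5-trimethoxyphenyl)-1-benzofuran-5-yl]-5,5-dimethyl-1,3-dioxane | Cc1c(-c2cc(OC)c(OC)c(OC)c2)oc2c(OC)cc(C3OCC(C)(C)CO3)cc12
A1 | alternative 1 | pentacarbonyl{methoxy[4-methyl-5-(3,4,5-trimethoxyphenyl)furan-2-yl]methylidene}chromium | COC(=[Cr])c1cc(C)c(-c2cc(OC)c(OC)c(OC)c2)o1.[C-]#[O+].[C-]#[O+].[C-]#[O+].[C-]#[O+].[C-]#[O+]
A2 | alternative 1 | tert-butyldimethyl(prop-2-yn-1-yloxy)silane | C#CCO[Si](C)(C)C(C)(C)C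
A3 | alternative 1 | 5-{[tert-butyl(dimethyl)silyl]oxymethyl}-7-methoxy-3-methyl-2-(3,4,5-trimethoxyphenyl)-1-benzofuran-4-ol | Cc1c(-c2cc(OC)c(OC)c(OC)c2)oc2c(OC)cc(CO[Si](C)(C)C(C)(C)C)c(O)c12
A4 | alternative 2 | 4-bromo-2-methoxy-6-[1-(4-methylbenzenesulfonyl)ethyl]phenol (racemic) | COc1cc(Br)cc(C(C)S(=O)(=O)c2ccc(C)cc2)c1O
A5 | alternative 2 | dimethyl(3,4,5-trimethoxybenzyl)sulfonium bromide | COc1cc(C[S+](C)C)cc(OC)c1OC.[Br-]
A6 | alternative 2 | trans-5-bromo-7-methoxy-3-methyl-2-(3,4,5-trimethoxyphenyl)-2,3-dihydro-1-benzofuran (racemic, one enantiomer drawn) | C[C@@H]1[C@@H](c2cc(OC)c(OC)c(OC)c2)Oc2c(OC)cc(Br)cc21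
A7 | alternative 3 | 4-methyl-5-(3,4,5-trimethoxyphenyl)furan-3-carbaldehyde | Cc1c(C=O)coc1-c1cc(OC)c(OC)c(OC)c1
A8 | alternative 3 | dimethyl succinate | COC(=O)CCC(=O)OC
A9 | alternative 3 | (E)-3-(methoxycarbonyl)-4-[4-methyl-5-(3,4,5-trimethoxyphenyl)furan-3-yl]but-3-enoic acid | COC(=O)/C(CC(=O)O)=C/c1coc(-c2cc(OC)c(OC)c(OC)c2)c1C
A10 | alternative 3 | methyl 7-acetoxy-3-methyl-2-(3,4,5-trimethoxyphenyl)-1-benzofuran-5-carboxylate | Cc1c(-c2cc(OC)c(OC)c(OC)c2)oc2c(OC(C)=O)cc(C(=O)OC)cc12
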